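In ring A and in ring B alike the last ring bond to be made is C1–C2. This exploits the fact that the edge C4–C5–C6–C1 of each quinone (carbonyl, oxygen-bearing carbon, methyl-bearing carbon, carbonyl) maps onto a 3-alkoxy-4-methylcyclobutenedione, and C2–C3 (hydroxylated carbon, tether carbon) onto a benzyloxyvinyl end of the thirteen-methylene tether; the rings differ only at O5 (methyl versus tert-butyl). One thermolysis of the mixed bis(4-alkenyl-4-hydroxycyclobutenone) should open both four-membered rings to dienylketenes and close both hexasubstituted hydroquinone rings. The precursor carries a (Z)-benzyl enol ether at each chain end, its inner carbon bonded to a cyclobutenone carbinol. Debenzylation, air oxidation and acidolysis finish.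

Key step: step 9

Remarks on the chemistry (assumptions and corrections):
- The target is achiral. Both rings are numbered C1(=O), C2(OH), C3(tether), C4(=O), C5(O), C6(CH3); thirteen CH2 groups join the two C3 atoms, so the C15 diacid supplies both C3 atoms and the tether.
- Enol ether geometry of precursor 20 is set as (Z,Z), benzyloxy cis to the carbinol carbon. Bromine–lithium exchange keeps geometry, and only an alkenyllithium with lithium cis to the β-oxygen persists at −78 °C; with lithium trans to oxygen, anti β-elimination of lithium benzyloxide to a terminal alkyne is expected. Benzyloxy therefore sits inward at the closing terminus in step 9.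
- The two tether ends are equivalent, so the mixed adduct can at best be half of the material, beside the two symmetrical adducts. Adding the first dione as the limiting reagent to the dilithio reagent, then the second in excess, makes this partition independent of the unequal reactivity of the two diones.
- Compound 20 is a tertiary allylic alcohol of an enol ether and is handled under buffered, acid-free conditions.

Step 1
Reactants: 1 pentadecanedioic acid
Product: 2 pentadecane-1,15-diol
Conditions: BH3·SMe2, THF, 0 °C to reflux; MeOH
Reagents that add atoms: none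
Why: Borane reduction of a carboxylic acid (via acyloxyboranes) is fast and selective for the primary alcohol, and the saturated chain offers nothing else to react.

Step 2
Reactants: 2 pentadecane-1,15-diol
Product: 3 pentadecanedial
Conditions: TEMPO (cat.), PhI(OAc)2, CH2Cl2, rt
Reagents that add atoms: none
Why: TEMPO-catalysed (oxoammonium) oxidation with PhI(OAc)2 as stoichiometric oxidant stops at the aldehyde in anhydrous CH2Cl2 and runs at room temperature, where the long-chain diol stays dissolved.

Step 3
Reactants: 4 benzyl chloromethyl ether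
Product: 5 (benzyloxymethyl)triphenylphosphonium chloride
Conditions: PPh3, toluene, rt to 60 °C
Reagents that add atoms: triphenylphosphine, c1ccc(cc1)P(c1ccccc1)c1ccccc1
Why: The α-chloro ether is a very reactive SN2 electrophile and quaternises PPh3 to the crystalline phosphonium salt (phosphonium salt formation).

Step 4
Reactants: 3 pentadecanedial; 5 (benzyloxymethyl)triphenylphosphonium chloride
Product: 7 1,17-bis(benzyloxy)heptadeca-1,16-diene (E/Z mixture at both enol ethers), via ylide 6 (not isolated)
Conditions: 5, KN(SiMe3)2, THF, −78 to 0 °C; then 3, −78 °C to rt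
Reagents that add atoms: none
Why: Wittig olefination with the non-stabilised alkoxymethylene ylide 6 turns each aldehyde into a benzyl enol ether, and the mixed geometry does not matter because the next step passes through sp3 carbons at both positions.

Step 5
Reactants: 7 1,17-bis(benzyloxy)heptadeca-1,16-diene
Product: 9 (1Z,16Z)-1,17-bis(benzyloxy)-2,16-dibromoheptadeca-1,16-diene, via tetrabromide 8 (not isolated)
Conditions: Br2 (2.05 equiv), CH2Cl2, −78 °C; then i-Pr2NEt, −78 to 40 °C; Et3N-buffered silica
Reagents that add atoms: bromine, BrBr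
Why: Bromination–dehydrobromination of an enol ether: Br2 adds across each electron-rich double bond and the amine removes HBr from the labile α-bromo ether, whose acetal-like centre epimerises by bromide exchange, so both Wittig isomers should funnel through the anti elimination that leaves bromine cis to benzyloxy and the chain trans to it (as in the preparation of cis-2-bromovinyl ethers), residual isomers being removed by chromatography.

Step 6
Reactants: 10 dimethyl squarate
Product: 13 3-methoxy-4-methylcyclobut-3-ene-1,2-dione, via lithium alkoxide 11 (not isolated), via trifluoroacetate 12 (not isolated)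
Conditions: MeLi, THF, −78 °C; (CF3CO)2O, −78 °C; aq NH4Cl
Reagents that add atoms: methyllithium, [Li]C; water, O
Why: Organolithium 1,2-addition to one squarate carbonyl, trifluoroacetylation of the alkoxide and hydrolytic 1,3-carbonyl transposition with loss of methanol is the standard conversion of a dialkyl squarate into a 3-alkoxy-4-alkylcyclobutenedione.

Step 7
Reactants: 14 di-tert-butyl squarate
Product: 17 3-tert-butoxy-4-methylcyclobut-3-ene-1,2-dione, via lithium alkoxide 15 (not isolated), via trifluoroacetate 16 (not isolated)
Conditions: MeLi, THF, −78 °C; (CF3CO)2O, −78 to 0 °C; cold aq NaHCO3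
Reagents that add atoms: methyllithium, [Li]C
Why: The same 1,2-addition and 1,3-carbonyl transposition applies, the allylic cation released from trifluoroacetate 16 shedding isobutene from the tert-butoxy group on the carbon that becomes the new carbonyl, while the remaining vinylogous tert-butyl ester survives the cold, briefly acidic medium before the bicarbonate quench.

Step 8
Reactants: 9 (1Z,16Z)-1,17-bis(benzyloxy)-2,16-dibromoheptadeca-1,16-diene; 17 3-tert-butoxy-4-methylcyclobut-3-ene-1,2-dione; 13 3-methoxy-4-methylcyclobut-3-ene-1,2-dione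
Product: 20 4-[(1Z,16Z)-1,17-bis(benzyloxy)-16-(2-tert-butoxy-1-hydroxy-3-methyl-4-oxocyclobut-2-en-1-yl)heptadeca-1,16-dien-2-yl]-4-hydroxy-3-methoxy-2-methylcyclobut-2-en-1-one (mixture of carbinol diastereomers), via dilithio reagent 18 (not isolated), via lithiated monoadduct 19 (not isolated)
Conditions: t-BuLi (4.05 equiv), THF, −78 °C; 17 (1.0 equiv) added slowly; then 13 (1.2 equiv); aq NH4Cl, −78 °C; Et3N-buffered silica
Reagents that add atoms: none
Why: Bromine–lithium exchange with retention gives an alkenyllithium whose lithium is cis to, and chelated by, the benzyloxy oxygen (no anti-periplanar β-elimination), and each C–Li then undergoes 1,2-addition to the more electrophilic carbonyl of a cyclobutenedione, the one flanked by the alkoxy-bearing carbon and not the vinylogous ester carbonyl, which later places CH3 para to the tether; the two carbinol centres form without control and are erased in step 9.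

Step 9
Reactants: 20 mixed (Z,Z)-bis(4-alkenyl-4-hydroxycyclobutenone)
Product: 23 3-(benzyloxy)-2-{13-[2-(benzyloxy)-5-tert-butoxy-3,6-dihydroxy-4-methylphenyl]tridecyl}-6-methoxy-5-methylbenzene-1,4-diol, via bis(dienylketene) 21 (not isolated), via bis(cyclohexadienone) 22 (not isolated)
Conditions: degassed toluene, 110 °C, Ar, base-washed glassware
Reagents that add atoms: none
Why: Each 4-hydroxycyclobutenone undergoes thermal conrotatory 4π ring opening in which the donor hydroxyl turns outward, so the alkenyl group ends up beside the ketene; the dienylketene then closes by disrotatory 6π electrocyclisation, joining the ketene carbon (C1) to the benzyloxy-bearing alkene carbon (C2), and the resulting 6-benzyloxycyclohexa-2,4-dienone enolises to the hydroquinone. The closest known reaction type is the Moore ring expansion of 4-alkenyl- and 4-aryl-4-hydroxycyclobutenones to hydroquinones. Ring A and ring B are each closed in the same mode, a 6π electrocyclisation of an acyclic dienylketene to a six-membered carbocycle, and the two events are independent because thirteen methylenes separate them. No stereocentre remains: the carbinol centres of 20 become sp2 on ring opening and the transient sp3 C2 is lost on tautomerisation. The step needs regiocontrol and torquoselectivity; the first is already fixed in 20 (methyl para to the tether, squarate oxygen beside methyl), the second is secured by the hydroxyl on the breaking bond. Benzyloxy sits inward at the closing terminus, which should slow but not block closure onto the unhindered sp ketene carbon, and the neutral, acid-free medium spares the enol ethers and the benzyl, methyl and tert-butyl ethers.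

Step 10
Reactants: 23 bis(hydroquinone) dibenzyl ether
Product: 25 3-[13-(5-tert-butoxy-2-hydroxy-6-methyl-1,4-benzoquinon-3-yl)tridecyl]-2-hydroxy-5-methoxy-6-methyl-1,4-benzoquinone, via hexahydroxy bis(arene) 24 (not isolated)
Conditions: H2 (1 atm), 10% Pd/C, EtOAc–MeOH, rt; filter under Ar; then air, rt
Reagents that add atoms: none
Why: Hydrogenolysis of the two aryl benzyl ethers over Pd/C leaves the methyl and tert-butyl ethers untouched, and the freed 1,2,4-trihydroxyarenes autoxidise in air to the 2-hydroxy-1,4-benzoquinones, the more stable para-quinone tautomer forming in each ring.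

Step 11
Reactants: 25 bis(hydroxyquinone) tert-butyl ether
Product: 26 2,5-dihydroxy-3-[13-(2-hydroxy-5-methoxy-6-methyl-1,4-benzoquinon-3-yl)tridecyl]-6-methyl-1,4-benzoquinone (target)
Conditions: CF3CO2H, CH2Cl2, 0 °C to rt
Reagents that add atoms: none
Why: Acidolysis of a tert-butyl ether: the tert-butyl enol ether of ring B is a vinylogous tert-butyl ester and ionises with loss of isobutene, whereas the vinylogous methyl ester of ring A and the hydroxyquinone units are inert to anhydrous acid.

Compound list
1 | pentadecanedioic acid | OC(=O)CCCCCCCCCCCCCC(=O)O | starting material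
2 | pentadecane-1,15-diol | OCCCCCCCCCCCCCCCO | intermediate
3 | pentadecanedial | O=CCCCCCCCCCCCCCC=O | intermediate
4 | benzyl chloromethyl ether | ClCOCc1ccccc1 | starting material
5 | (benzyloxymethyl)triphenylphosphonium chloride | [Cl-].c1ccccc1COC[P+](c1ccccc1)(c1ccccc1)c1ccccc1 | intermediate
6 | (benzyloxymethylidene)triphenylphosphorane (ylide, not isolated) | c1ccccc1COC=P(c1ccccc1)(c1ccccc1)c1ccccc1 | intermediate
7 | 1,17-bis(benzyloxy)heptadeca-1,16-diene (E/Z mixture at both enol ethers; SMILES without double-bond descriptors) | c1ccccc1COC=CCCCCCCCCCCCCCC=COCc1ccccc1 | intermediate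
8 | 1,17-bis(benzyloxy)-1,2,16,17-tetrabromoheptadecane (mixture of diastereomers, not isolated) | c1ccccc1COC(Br)C(Br)CCCCCCCCCCCCCC(Br)C(Br)OCc1ccccc1 | intermediate
9 | (1Z,16Z)-1,17-bis(benzyloxy)-2,16-dibromoheptadeca-1,16-diene (bromine cis to benzyloxy at both ends) | c1ccccc1CO/C=C(Br)/CCCCCCCCCCCCC/C(Br)=C/OCc1ccccc1 | intermediate
10 | dimethyl squarate (3,4-dimethoxycyclobut-3-ene-1,2-dione) | COC1=C(OC)C(=O)C1=O | starting material
11 | lithium 2,3-dimethoxy-1-methyl-4-oxocyclobut-2-en-1-olate (racemic, not isolated) | COC1=C(OC)C(C)([O-])C1=O.[Li+] | intermediate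
12 | 2,3-dimethoxy-1-methyl-4-oxocyclobut-2-en-1-yl trifluoroacetate (racemic, not isolated) | COC1=C(OC)C(C)(OC(=O)C(F)(F)F)C1=O | intermediate
13 | 3-methoxy-4-methylcyclobut-3-ene-1,2-dione | COC1=C(C)C(=O)C1=O | intermediate
14 | di-tert-butyl squarate (3,4-di-tert-butoxycyclobut-3-ene-1,2-dione) | CC(C)(C)OC1=C(OC(C)(C)C)C(=O)C1=O | starting material
15 | lithium 2,3-di-tert-butoxy-1-methyl-4-oxocyclobut-2-en-1-olate (racemic, not isolated) | CC(C)(C)OC1=C(OC(C)(C)C)C(C)([O-])C1=O.[Li+] | intermediate
16 | 2,3-di-tert-butoxy-1-methyl-4-oxocyclobut-2-en-1-yl trifluoroacetate (racemic, not isolated) | CC(C)(C)OC1=C(OC(C)(C)C)C(C)(OC(=O)C(F)(F)F)C1=O | intermediate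
17 | 3-tert-butoxy-4-methylcyclobut-3-ene-1,2-dione | CC(C)(C)OC1=C(C)C(=O)C1=O | intermediate
18 | (1E,16E)-1,17-bis(benzyloxy)-2,16-dilithioheptadeca-1,16-diene (lithium cis to benzyloxy at both ends, not isolated) | c1ccccc1CO/C=C([Li])/CCCCCCCCCCCCC/C([Li])=C/OCc1ccccc1 | intermediate
19 | lithium 2-tert-butoxy-1-[(1Z,16E)-1,17-bis(benzyloxy)-16-lithioheptadeca-1,16-dien-2-yl]-3-methyl-4-oxocyclobut-2-en-1-olate (racemic, not isolated) | c1ccccc1CO/C=C([Li])/CCCCCCCCCCCCC/C(=C/OCc1ccccc1)C2(O[Li])C(OC(C)(C)C)=C(C)C2=O | intermediate
20 | 4-[(1Z,16Z)-1,17-bis(benzyloxy)-16-(2-tert-butoxy-1-hydroxy-3-methyl-4-oxocyclobut-2-en-1-yl)heptadeca-1,16-dien-2-yl]-4-hydroxy-3-methoxy-2-methylcyclobut-2-en-1-one (key-step precursor; benzyloxy cis to the carbinol carbon at both ends; mixture of carbinol diastereomers) | c1ccccc1CO/C=C(/CCCCCCCCCCCCC/C(=C/OCc2ccccc2)C3(O)C(OC(C)(C)C)=C(C)C3=O)C4(O)C(OC)=C(C)C4=O | intermediate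
21 | bis(dienylketene): each end O=C=C(CH3)–C(OR)=C(OH)–C(tether)=CH–OBn with ketene and alkenyl cis on the C(OR)=C(OH) bond, R = CH3 at one end and tert-butyl at the other (not isolated) | C(=C/OCc1ccccc1)(/C(O)=C(/OC)C(C)=C=O)CCCCCCCCCCCCC/C(=C/OCc2ccccc2)/C(O)=C(/OC(C)(C)C)C(C)=C=O | intermediate
22 | bis(cyclohexa-2,4-dienone): each end a 6-(benzyloxy)-4-hydroxy-2-methylcyclohexa-2,4-dien-1-one carrying the tether at C5 and methoxy (ring A) or tert-butoxy (ring B) at C3 (mixture of diastereomers at the two C6 centres, not isolated) | O=C1C(C)=C(OC)C(O)=C(CCCCCCCCCCCCCC2=C(O)C(OC(C)(C)C)=C(C)C(=O)C2OCc3ccccc3)C1OCc4ccccc4 | intermediate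
23 | 3-(benzyloxy)-2-{13-[2-(benzyloxy)-5-tert-butoxy-3,6-dihydroxy-4-methylphenyl]tridecyl}-6-methoxy-5-methylbenzene-1,4-diol (key-step product) | COc1c(C)c(O)c(OCc2ccccc2)c(CCCCCCCCCCCCCc3c(OCc4ccccc4)c(O)c(C)c(OC(C)(C)C)c3O)c1O | intermediate
24 | 3-[13-(5-tert-butoxy-2,3,6-trihydroxy-4-methylphenyl)tridecyl]-5-methoxy-6-methylbenzene-1,2,4-triol (not isolated) | COc1c(C)c(O)c(O)c(CCCCCCCCCCCCCc2c(O)c(O)c(C)c(OC(C)(C)C)c2O)c1O | intermediate
25 | 3-[13-(5-tert-butoxy-2-hydroxy-6-methyl-1,4-benzoquinon-3-yl)tridecyl]-2-hydroxy-5-methoxy-6-methyl-1,4-benzoquinone | COC1=C(C)C(=O)C(O)=C(CCCCCCCCCCCCCC2=C(O)C(=O)C(C)=C(OC(C)(C)C)C2=O)C1=O | intermediate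
26 | 2,5-dihydroxy-3-[13-(2-hydroxy-5-methoxy-6-methyl-1,4-benzoquinon-3-yl)tridecyl]-6-methyl-1,4-benzoquinone (CNP0107579.0, no stereocentre) | COC1=C(C)C(=O)C(O)=C(CCCCCCCCCCCCCC2=C(O)C(=O)C(C)=C(O)C2=O)C1=O | target

Total step count: 11.
Longest linear sequence: 8 steps (steps 1, 2, 4, 5, 8, 9, 10, 11).

Steps most likely to fail

Step 9. With benzyloxy pointing inward at the closing terminus, the 6π closure may be slow enough for the ketene to be diverted. It could be captured by the neighbouring hydroxyl after the minor, inward sense of rotation (lactone formation), or the tertiary allylic carbinol could ionise. Fallback: the hydroxyls are masked before heating. Setting out from 20, Me3SiCl and imidazole in DMF should give the bis(trimethylsilyl ether) of 20 F1. Thermolysis in degassed xylene at 140 °C, where the silyloxy group still rotates outward but can no longer add to the ketene, should give the bis(4-trimethylsilyloxyphenol) F2. Bu4NF buffered with AcOH in THF then removes both silyl groups, and the route is rejoined at 23.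

Step 8. Addition beside the bulky tert-butoxy group may be slow or may leak to the vinylogous ester carbonyl, and the tert-butyl enol ether may be shed on work-up, so that the mixed adduct is contaminated beyond separation. Fallback: ring B carries its second oxygen as a benzyl ether. Setting out from 17, CF3CO2H in CH2Cl2 should give 3-hydroxy-4-methylcyclobut-3-ene-1,2-dione F3, and Ag2O with benzyl bromide in Et2O should give 3-(benzyloxy)-4-methylcyclobut-3-ene-1,2-dione F4, whose primary alkoxy group matches that of 13 in size and reactivity. Sequential addition of F4 and 13 to the dilithio reagent 18, as in step 8, should give the mixed (Z,Z)-bis-adduct F5 (methoxy on one ring, benzyloxy on the other). Heating in toluene should give the tribenzyl bis(hydroquinone) F6, and hydrogenolysis over 10% Pd/C the heptahydroxy bis(arene) F7. Air should oxidise F7 to both quinone rings at once, so the route is rejoined at 26 and the acid step is not needed.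

Step 5. Elimination without geometric preference would leave chain ends with bromine trans to benzyloxy, which lose lithium benzyloxide on exchange in step 8; bromide may also dealkylate the α-bromo benzyl ether before the amine acts. Fallback: the bromo enol ether is assembled with defined geometry from an alkyne. Setting out from 3, dimethyl (1-diazo-2-oxopropyl)phosphonate with K2CO3 in MeOH (Ohira–Bestmann alkynylation) should give heptadeca-1,16-diyne F8. Syn-bromoboration with BBr3 in CH2Cl2 at −78 °C places bromine on the inner carbon and boron on the terminal carbon on the same side, giving the bis(dibromoborane) F9, which pinacol converts into the bis(pinacol boronate) F10. Copper-promoted coupling of the alkenylboronate with benzyl alcohol (Cu(OAc)2, Et3N, air, rt; Chan–Lam-type etherification) replaces boron by benzyloxy with retention, and the route is rejoined at 9.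

Further compounds
F1 | step 9 | bis(trimethylsilyl ether) of 20 (both carbinol oxygens silylated; mixture of diastereomers) | c1ccccc1CO/C=C(/CCCCCCCCCCCCC/C(=C/OCc2ccccc2)C3(O[Si](C)(C)C)C(OC(C)(C)C)=C(C)C3=O)C4(O[Si](C)(C)C)C(OC)=C(C)C4=O
F2 | step 9 | bis(4-trimethylsilyloxyphenol) analogue of 23 (silyl on the oxygens flanked by tether and squarate oxygen) | COc1c(C)c(O)c(OCc2ccccc2)c(CCCCCCCCCCCCCc3c(OCc4ccccc4)c(O)c(C)c(OC(C)(C)C)c3O[Si](C)(C)C)c1O[Si](C)(C)C
F3 | step 8 | 3-hydroxy-4-methylcyclobut-3-ene-1,2-dione | CC1=C(O)C(=O)C1=O
F4 | step 8 | 3-(benzyloxy)-4-methylcyclobut-3-ene-1,2-dione | CC1=C(OCc2ccccc2)C(=O)C1=O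
F5 | step 8 | 4-[(1Z,16Z)-1,17-bis(benzyloxy)-16-(2-(benzyloxy)-1-hydroxy-3-methyl-4-oxocyclobut-2-en-1-yl)heptadeca-1,16-dien-2-yl]-4-hydroxy-3-methoxy-2-methylcyclobut-2-en-1-one (mixture of carbinol diastereomers) | c1ccccc1CO/C=C(/CCCCCCCCCCCCC/C(=C/OCc2ccccc2)C3(O)C(OCc5ccccc5)=C(C)C3=O)C4(O)C(OC)=C(C)C4=O
F6 | step 8 | 3-(benzyloxy)-2-{13-[2,5-bis(benzyloxy)-3,6-dihydroxy-4-methylphenyl]tridecyl}-6-methoxy-5-methylbenzene-1,4-diol | COc1c(C)c(O)c(OCc2ccccc2)c(CCCCCCCCCCCCCc3c(OCc4ccccc4)c(O)c(C)c(OCc5ccccc5)c3O)c1O
F7 | step 8 | 3-[13-(2,3,5,6-tetrahydroxy-4-methylphenyl)tridecyl]-5-methoxy-6-methylbenzene-1,2,4-triol | COc1c(C)c(O)c(O)c(CCCCCCCCCCCCCc2c(O)c(O)c(C)c(O)c2O)c1O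
F8 | step 5 | heptadeca-1,16-diyne | C#CCCCCCCCCCCCCCC#C
F9 | step 5 | (1Z,16Z)-2,16-dibromo-1,17-bis(dibromoboryl)heptadeca-1,16-diene | BrB(Br)/C=C(Br)/CCCCCCCCCCCCC/C(Br)=C/B(Br)Br
F10 | step 5 | 2,2'-[(1Z,16Z)-2,16-dibromoheptadeca-1,16-diene-1,17-diyl]bis(4,4,5,5-tetramethyl-1,3,2-dioxaborolane) | CC1(C)OB(OC1(C)C)/C=C(Br)/CCCCCCCCCCCCC/C(Br)=C/B1OC(C)(C)C(C)(C)O1
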